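The earlier runs and the new flask are simulated on assumed constants; noise was put on by code.

Count X against E first, with one to one as the zero of the scale.

all flasks: J 5.3 mM

| charge | E | X | remark | time | volume of the second phase over the first |
|---|---|---|---|---|---|
| maple | 0.092 M | 0.28 M | run made earlier |  |  |
| dawn | 0.092 M | 0.184 M |  | 4.0 h | 2.0 |
| winter | 0.40 M | 0.184 M |  | 15 h | 2.0 |

- maple (time / h: Z / %): 0.333: 46; 0.667: 69; 1.00: 80; 1.33: 83; 1.50: 88; 2.00: 94; 2.50: 95

(standard deviation of a reading: 1.5 percentage points)

- what is said of Z includes G
- in the second phase: X, L; everything else is in the first
- charges count per volume of the first phase; a concentration in a rate is the amount of a species over the volume of its own phase; every rate counts per litre of the first phase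
- G is a solid; its amount is given per volume of the solution
- the numbers in the tables scatter with a standard deviation of 1.5 percentage points
- on the list of suspects stand: J + X <-> Q + L; E + Q -> Z + J; G <-> Z
- the earlier runs hold the two phases in the same ratio of volumes as the flask asked about

- the flask that ends with the higher amount of Z, in percent of the E charged, or "neither" when 2 percentage points or less lies between them (dawn / winter / neither)
- final Z, as a percentage of the E charged, in dawn
- final Z, as a percentage of the E charged, in winter

Minutes. The first member reported that in the maple run Z read 46 % after 0.333 h, a first-order constant of 1.85 /h as a reading, and 95 % after 2.50 h. The second member pointed out that the suspects J + X <-> Q + L and E + Q -> Z + J give J back and spend one X per E turned to Z, with G counted in Z, and asked that the charges be compared, both being counted per litre of the first phase. Maple stands at 3.04 X per E and dawn at 2.00, above the zero, so X leaves room for the whole E charge there. Winter lies below the zero, which makes X the limiting reagent. For winter the minutes record 46.0 %: the X ceiling, which is the X charged over the E charged, read as the percent of E that can become Z when that ratio is under one.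

The first member objected that a ceiling does not say it is reached. The second answered that one over the maple constant, 0.541 h, is far shorter than winter's 15 h, so winter has the time if its X goes at anything like that pace. The meeting's own reckoning put winter at 46.0 % and dawn, with less X than maple but a longer run, near 95 %, with dawn ahead.

The forecast, made by someone who saw only these runs, was then read: dawn ahead, 95 % in dawn, 45.5 % in winter, on the ground that “the second phase's oxidant caps the yield”; its winter figure stands lower than the meeting's 46.0 %.

The simulation puts dawn ahead, with 95.4 % in dawn and 46.0 % in winter, so the forecast stands within its tolerance.

    J + X ⇌ Q + L (K = 0.180, k = 51.3 /M/min)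
    E + Q → Z + J (k = 10.6 /M/min)
    G ⇌ Z, rate k3*(cs3 - [Z]) while solid is left; crystals form when [Z] > cs3 (solubility = 3.40 mM, k = 0.129 /min)

In winter, half of the turnover of J + X to Q + L up to the asked time is done by 0.340 h, far earlier than the end of the run at 15 h. At 7.50 h winter's X already reads 0.248 % of its charge and Z reads 45.9 %, against the ceiling of 46.0 %. For the neighbour of winter with 0.68 M of E, the ceiling gives 27.1 %. The computed flask ends at 27.1 %, with 0 % of its X left.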